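The plan reads ring B as a cyclohexanone plus one carbon. The C1–C2=C3(Me) enone segment of the seven-membered ring B is bonded directly to the quaternary C7, so taking out C2 leaves a trans-hydrindanone whose C1 carbonyl is flanked by C7 and the methyl-bearing C3. The key step puts C2 back in one operation: cyclopropanation of the C1=C3 silyl enol ether and oxidative opening of the siloxycyclopropane enlarge the six-membered ring to ring B and give the conjugated C1 enone as a single regioisomer. The precursor is the C1=C3 trimethylsilyl enol ether of the trans-fused hydrindanone with C5–OTBS, C10–OTMS and the C5, C6, C7 and C10 stereocentres already in place.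

Key step: step 13

Remark on labels: atoms carry the numbers of the target (ring B: C1–C2–C3–C4–C5–C6–C7; ring A: C6–C7–C8–C9–C10; before step 13 C2 is absent and C1 is bonded to C3); β is the face of the C7 methyl, α the opposite face; in this numbering the target is 1R,5S,6S,7S,10R.

Assumption: a ketoreductase that gives the (1R,2S) hydroxy ketone 4 is available from a commercial enzyme panel; only the quaternary centre is carried to the target, because the carbinol is oxidised in step 10.

Remark: the centres at C3 of 16 and 19 and at C1 and C3 of 18 are not controlled and are left open in the SMILES, since they become trigonal again; the tertiary C10 trimethylsilyl ether is a spectator, and any part of it lost in steps 13 to 15 converges in step 16.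

Step 1
Reactants: 1 2-methylcyclohexane-1,3-dione; 2 acrylonitrile
Product: 3 3-(1-methyl-2,6-dioxocyclohexyl)propanenitrile
Conditions: Et3N (cat.), H2O–MeCN, 60 °C
Reagents that add atoms: none
Why: Michael addition (cyanoethylation) of the acidic 2-methyl-1,3-dione to acrylonitrile should install the C8–C9–C10 chain on the future quaternary C7, which is not yet a stereocentre because the two ring carbonyls are equivalent.

Step 2
Reactants: 3 3-(1-methyl-2,6-dioxocyclohexyl)propanenitrile
Product: 4 3-[(1R,2S)-2-hydroxy-1-methyl-6-oxocyclohexyl]propanenitrile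
Conditions: ketoreductase (from a screening panel), NADP+ (cat.), i-PrOH, phosphate buffer pH 7, 30 °C
Reagents that add atoms: none
Why: Enzymatic desymmetrising carbonyl reduction of a prochiral 2,2-disubstituted cyclohexane-1,3-dione should reduce one enantiotopic carbonyl only (the nitrile is inert), which fixes the quaternary C7 and gives the C1 carbinol cis to the methyl, the enzyme being chosen for this isomer.

Step 3
Reactants: 4 3-[(1R,2S)-2-hydroxy-1-methyl-6-oxocyclohexyl]propanenitrile
Product: 5 3-[(1R,2S)-1-methyl-6-oxo-2-(triethylsilyloxy)cyclohexyl]propanenitrile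
Conditions: Et3SiCl, imidazole, CH2Cl2, 0 → 25 °C
Reagents that add atoms: chlorotriethylsilane, CC[Si](CC)(CC)Cl
Why: Silyl ether formation on the only hydroxyl masks C1–OH for the dehydration and organometallic steps, the mild base avoiding retro-aldol cleavage of the β-hydroxy ketone.

Step 4
Reactants: 5 3-[(1R,2S)-1-methyl-6-oxo-2-(triethylsilyloxy)cyclohexyl]propanenitrile
Product: 7 cis-fused α-ketol (C1 OSiEt3 β; C6 OH β; C10 ketone), via hydroxy imine 6 (not isolated)
Conditions: SmI2 (2.5 equiv), t-BuOH, THF, visible light, 25 °C; then aqueous citric acid, 0 °C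
Reagents that add atoms: water, O (the C10 carbonyl oxygen)
Why: Ketyl–nitrile reductive cyclisation, in which SmI2 (divalent samarium) reduces the C6 ketone to a ketyl that adds 5-exo to the nitrile carbon C10 and the imine is hydrolysed only on work-up, should close ring A as the α-ketol, expected cis-fused (C6–OH β), a centre that is erased in step 5.

Step 5
Reactants: 7 cis-fused α-ketol
Product: 8 bicyclic enone (C10 ketone conjugated with C5=C6; C1 OSiEt3 β)
Conditions: SOCl2, pyridine, CH2Cl2, –10 → 0 °C
Reagents that add atoms: none
Why: Dehydration of the tertiary α-ketol through its chlorosulfite (E2) can only run towards C5, since C7 and C10 bear no hydrogen, and should give the conjugated C5=C6 enone as a single regioisomer.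

Step 6
Reactants: 8 bicyclic enone
Product: 9 tertiary allylic alcohol (C10 OH β and isopropyl α; C5=C6; C1 OSiEt3 β)
Conditions: i-PrMgCl, CeCl3, THF, –78 → 0 °C; aq. NH4Cl
Reagents that add atoms: isopropylmagnesium chloride, CC(C)[Mg]Cl
Why: Organocerium 1,2-addition (CeCl3 suppresses enolisation and conjugate addition) should attack the C10 carbonyl from the α face, because the pseudo-axial C7 methyl blocks the β trajectory, which sets C10 with hydroxyl β and isopropyl α as in the target.

Step 7
Reactants: 9 tertiary allylic alcohol
Product: 11 trans-fused diol (C5 OH α; C6 H α; C10 OH β; C1 OSiEt3 β), via alkylborane 10 (not isolated)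
Conditions: BH3·THF (excess), THF, 0 → 25 °C; then 3 M NaOH, 30% H2O2, 0 °C
Reagents that add atoms: hydrogen peroxide, OO (oxygen on C5); borane–tetrahydrofuran, B.C1CCOC1 (boron of 10 only)
Why: Hydroboration–oxidation, a syn addition to the trisubstituted C5=C6 alkene with boron on the less substituted C5, should occur on the α face, away from the two pseudo-axial β groups next to C6 (C7 methyl and C10 oxygen), so that C6–H (trans ring fusion) and, after oxidation with retention, the equatorial C5–OH are set together.

Step 8
Reactants: 11 trans-fused diol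
Product: 12 C5 tert-butyldimethylsilyl ether of diol 11 (C10 OH free; C1 OSiEt3)
Conditions: t-BuMe2SiCl, imidazole, DMF, 40 °C
Reagents that add atoms: tert-butylchlorodimethylsilane, CC(C)(C)[Si](C)(C)Cl
Why: Silylation with the chlorosilane and imidazole distinguishes the secondary C5 hydroxyl from the hindered tertiary C10 hydroxyl, which is left free.

Step 9
Reactants: 12 C5 tert-butyldimethylsilyl ether
Product: 13 C1 alcohol (C1 OH β; C5 OTBS; C10 OH)
Conditions: PPTS (cat.), MeOH–CH2Cl2, 0 °C
Reagents that add atoms: none
Why: Acid-catalysed methanolysis cleaves a triethylsilyl ether much faster than a tert-butyldimethylsilyl ether, so only C1–OH should be released.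

Step 10
Reactants: 13 C1 alcohol
Product: 14 trans-hydrindanone (C1 ketone; C5 OTBS; C10 OH)
Conditions: Dess–Martin periodinane, CH2Cl2, 25 °C
Reagents that add atoms: none
Why: Dess–Martin oxidation converts the only secondary alcohol into the C1 ketone, the tertiary C10 alcohol and the silyl ether being inert.

Step 11
Reactants: 14 trans-hydrindanone
Product: 16 C3-methyl trans-hydrindanone (C3 epimers; C5 OTBS; C10 OH), via lithium enolate 15 (not isolated)
Conditions: LiN(i-Pr)2 (2.1 equiv), THF, –78 °C; then MeI, –78 → –30 °C
Reagents that add atoms: iodomethane, CI; lithium diisopropylamide, [Li]N(C(C)C)C(C)C (lithium of 15 only)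
Why: Enolate alkylation, in which the C1 ketone can enolise only towards C3 because C7 is quaternary and the enolate carbon is methylated far faster than the hindered tertiary alkoxide, should give the C3 monomethyl ketone, whose new centre is irrelevant since C3 becomes trigonal in step 12.

Step 12
Reactants: 16 C3-methyl trans-hydrindanone
Product: 17 C1=C3 trimethylsilyl enol ether (C5 OTBS; C10 OTMS; 5S,6S,7S,10R)
Conditions: Me3SiOTf, Et3N, CH2Cl2, 0 → 25 °C
Reagents that add atoms: trimethylsilyl trifluoromethanesulfonate, C[Si](C)(C)OS(=O)(=O)C(F)(F)F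
Why: Soft enolisation (silyl triflate and amine) gives the only possible, tetrasubstituted C1=C3 silyl enol ether and caps the tertiary C10 hydroxyl in the same operation.

Step 13
Reactants: 17 C1=C3 trimethylsilyl enol ether
Product: 20 bicyclic C1 enone with C2=C3 (C5 OTBS; C10 OTMS; 5S,6S,7S,10R), via siloxycyclopropane 18 (not isolated), via chloro ketone 19 (not isolated)
Conditions: Et2Zn, CH2I2, CH2Cl2, 0 → 25 °C; then FeCl3, DMF, 0 °C; then NaOAc, MeOH, 65 °C
Reagents that add atoms: diiodomethane, ICI (the C2 methylene); iron trichloride, Cl[Fe](Cl)Cl (chlorine of 19 only)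
Why: The zinc carbenoid EtZnCH2I transfers its methylene in a concerted fashion to the electron-rich C1=C3 enol ether (bonds C1–C2 and C2–C3), FeCl3 (trivalent iron) then oxidises the siloxycyclopropane by one electron, the oxygen-centred radical cleaves the internal C1–C3 bond (β-scission) to leave the C1 carbonyl and a tertiary C3 radical in a seven-membered ring, this radical takes chlorine from a second FeCl3, and acetate finally removes HCl across C2–C3 (E1cB). The closest known reaction type is the Saegusa–Ito one-carbon ring expansion of cyclic silyl enol ethers. The transient three-membered ring is closed by [2+1] addition of the carbenoid to the alkene, whereas ring B is not closed end to end but arises by enlargement, when the bond shared by the two rings of the bicyclo[4.1.0]heptane unit breaks. No stereocentre is formed in the product: the two cyclopropane centres are transient, and C5, C6, C7 and C10 lie away from the reacting atoms. The step needs regioselectivity only, and the substrate secures it: quaternary C7 allows a single enol ether and so a single site of insertion, the C3 methyl makes the ring-enlarged radical tertiary so that the internal and not an external cyclopropane bond breaks, and HCl is lost towards C2 because only that direction gives the conjugated enone.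

Step 14
Reactants: 20 bicyclic C1 enone
Product: 21 (1R) allylic alcohol (C1 OH α; C5 OTBS; C10 OTMS)
Conditions: (S)-2-methyl-CBS-oxazaborolidine (1 equiv), BH3·SMe2, THF, –30 °C; then MeOH
Reagents that add atoms: none
Why: Corey–Bakshi–Shibata reduction, with the quaternary C7 as the large and the vinylic C2 as the small carbonyl substituent, should direct hydride under reagent control to the face that gives the 1R alcohol (hydroxyl α, trans to the C7 methyl), the β,β-disubstituted enone being reduced 1,2.

Step 15
Reactants: 21 (1R) allylic alcohol; 22 angelic acid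
Product: 24 C1 angelate (C5 OTBS; C10 OTMS), via mixed anhydride 23 (not isolated)
Conditions: 22, 2,4,6-trichlorobenzoyl chloride, Et3N, toluene, 25 °C; then 21, 80 °C
Reagents that add atoms: 2,4,6-trichlorobenzoyl chloride, ClC(=O)c1c(Cl)cc(Cl)cc1Cl (aroyl part of 23 only; nothing of it remains in 24)
Why: Yamaguchi esterification through the mixed anhydride without a nucleophilic acyl-transfer catalyst, conditions under which angelates are known to keep their Z geometry, acylates the only free hydroxyl (C1) with retention.

Step 16
Reactants: 24 C1 angelate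
Product: 25 C1 angelate C5,C10-diol
Conditions: HF·pyridine, pyridine, THF, 0 → 25 °C
Reagents that add atoms: none
Why: Fluoride-mediated desilylation under buffered, weakly acidic conditions removes both silyl ethers and should leave the allylic angelate untouched.

Step 17
Reactants: 26 4-hydroxybenzoic acid
Product: 28 4-(tert-butyldimethylsilyloxy)benzoic acid, via silyl ester 27 (not isolated)
Conditions: t-BuMe2SiCl (2.5 equiv), imidazole, DMF, 25 °C; then AcOH–THF–H2O, 25 °C
Reagents that add atoms: tert-butylchlorodimethylsilane, CC(C)(C)[Si](C)(C)Cl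
Why: Exhaustive silylation followed by selective hydrolysis of the far more labile silyl ester leaves the phenol masked as its silyl ether and the carboxylic acid free.

Step 18
Reactants: 25 C1 angelate C5,C10-diol; 28 4-(tert-butyldimethylsilyloxy)benzoic acid
Product: 29 C1 angelate C5 4-(tert-butyldimethylsilyloxy)benzoate (C10 OH free)
Conditions: EDC·HCl, DMAP, CH2Cl2, 25 °C
Reagents that add atoms: none
Why: Steglich esterification acylates the secondary C5 hydroxyl with retention and leaves the hindered tertiary C10 hydroxyl free.

Step 19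
Reactants: 29 C1 angelate C5 4-(tert-butyldimethylsilyloxy)benzoate
Product: 30 CNP0273650.2
Conditions: HF·pyridine, pyridine, THF, 25 °C
Reagents that add atoms: none
Why: Desilylation of the aryl silyl ether with buffered HF·pyridine frees the phenol under non-basic conditions, so that neither ester should migrate and the angelate should not isomerise.

Compound list
1 | 2-methylcyclohexane-1,3-dione | CC1C(=O)CCCC1=O | starting material
2 | acrylonitrile | C=CC#N | starting material
3 | 3-(1-methyl-2,6-dioxocyclohexyl)propanenitrile | N#CCCC1(C)C(=O)CCCC1=O | intermediate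
4 | 3-[(1R,2S)-2-hydroxy-1-methyl-6-oxocyclohexyl]propanenitrile (hydroxyl cis to methyl; carbinol = C1, quaternary carbon = C7, ketone = C6) | O[C@H]1CCCC(=O)[C@]1(C)CCC#N | intermediate
5 | 3-[(1R,2S)-1-methyl-6-oxo-2-(triethylsilyloxy)cyclohexyl]propanenitrile | CC[Si](CC)(CC)O[C@H]1CCCC(=O)[C@]1(C)CCC#N | intermediate
6 | cis-fused α-hydroxy imine (C1 OSiEt3 β; C6 OH β; C10 C=NH) | CC[Si](CC)(CC)O[C@H]1CCC[C@@]2(O)[C@]1(C)CCC2=N | intermediate (not isolated)
7 | cis-fused α-ketol (C1 OSiEt3 β; C6 OH β; C10 ketone) | CC[Si](CC)(CC)O[C@H]1CCC[C@@]2(O)[C@]1(C)CCC2=O | intermediate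
8 | bicyclic enone (C10 ketone conjugated with C5=C6; C1 OSiEt3 β) | CC[Si](CC)(CC)O[C@H]1CCC=C2[C@]1(C)CCC2=O | intermediate
9 | tertiary allylic alcohol (C10 OH β, isopropyl α; C5=C6; C1 OSiEt3 β) | CC[Si](CC)(CC)O[C@H]1CCC=C2[C@]1(C)CC[C@@]2(O)C(C)C | intermediate
10 | C5 alkylborane, drawn as the monoalkylborane (BH2 α on C5; H α on C6) | CC[Si](CC)(CC)O[C@H]1CC[C@H](B)[C@@H]2[C@]1(C)CC[C@@]2(O)C(C)C | intermediate (not isolated)
11 | trans-fused diol (C5 OH α; C6 H α; C10 OH β; C1 OSiEt3 β) | CC[Si](CC)(CC)O[C@H]1CC[C@H](O)[C@@H]2[C@]1(C)CC[C@@]2(O)C(C)C | intermediate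
12 | C5 tert-butyldimethylsilyl ether of 11 (C10 OH free; C1 OSiEt3) | CC[Si](CC)(CC)O[C@H]1CC[C@H](O[Si](C)(C)C(C)(C)C)[C@@H]2[C@]1(C)CC[C@@]2(O)C(C)C | intermediate
13 | C1 alcohol (C1 OH β; C5 OTBS; C10 OH) | O[C@H]1CC[C@H](O[Si](C)(C)C(C)(C)C)[C@@H]2[C@]1(C)CC[C@@]2(O)C(C)C | intermediate
14 | trans-hydrindanone (C1 ketone; C5 OTBS; C10 OH) | O=C1CC[C@H](O[Si](C)(C)C(C)(C)C)[C@@H]2[C@]1(C)CC[C@@]2(O)C(C)C | intermediate
15 | dilithium salt of 14 (C1=C3 enolate; C10 alkoxide) | [Li]OC1=CC[C@H](O[Si](C)(C)C(C)(C)C)[C@@H]2[C@]1(C)CC[C@@]2(O[Li])C(C)C | intermediate (not isolated)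
16 | C3-methyl trans-hydrindanone (C3 epimers, centre left open; C5 OTBS; C10 OH) | O=C1C(C)C[C@H](O[Si](C)(C)C(C)(C)C)[C@@H]2[C@]1(C)CC[C@@]2(O)C(C)C | intermediate
17 | C1=C3 trimethylsilyl enol ether of the trans-hydrindanone (C5 OTBS; C10 OTMS) | C[Si](C)(C)OC1=C(C)C[C@H](O[Si](C)(C)C(C)(C)C)[C@@H]2[C@]1(C)CC[C@@]2(O[Si](C)(C)C)C(C)C | intermediate
18 | siloxycyclopropane (C2 methylene bridging C1 and C3; cyclopropane centres left open) | C[Si](C)(C)OC13CC1(C)C[C@H](O[Si](C)(C)C(C)(C)C)[C@@H]2[C@]3(C)CC[C@@]2(O[Si](C)(C)C)C(C)C | intermediate (not isolated)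
19 | ring-enlarged 3-chloro-3-methyl ketone (C3 left open) | O=C1CC(C)(Cl)C[C@H](O[Si](C)(C)C(C)(C)C)[C@@H]2[C@]1(C)CC[C@@]2(O[Si](C)(C)C)C(C)C | intermediate (not isolated)
20 | bicyclic C1 enone with C2=C3 (C5 OTBS; C10 OTMS) | O=C1C=C(C)C[C@H](O[Si](C)(C)C(C)(C)C)[C@@H]2[C@]1(C)CC[C@@]2(O[Si](C)(C)C)C(C)C | intermediate
21 | (1R) allylic alcohol (C1 OH α; C5 OTBS; C10 OTMS) | O[C@@H]1C=C(C)C[C@H](O[Si](C)(C)C(C)(C)C)[C@@H]2[C@]1(C)CC[C@@]2(O[Si](C)(C)C)C(C)C | intermediate
22 | angelic acid, (Z)-2-methylbut-2-enoic acid | C/C=C(/C)C(=O)O | starting material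
23 | angelic 2,4,6-trichlorobenzoic anhydride | C/C=C(/C)C(=O)OC(=O)c1c(Cl)cc(Cl)cc1Cl | intermediate (not isolated)
24 | C1 angelate (C5 OTBS; C10 OTMS) | C/C=C(/C)C(=O)O[C@@H]1C=C(C)C[C@H](O[Si](C)(C)C(C)(C)C)[C@@H]2[C@]1(C)CC[C@@]2(O[Si](C)(C)C)C(C)C | intermediate
25 | C1 angelate C5,C10-diol | C/C=C(/C)C(=O)O[C@@H]1C=C(C)C[C@H](O)[C@@H]2[C@]1(C)CC[C@@]2(O)C(C)C | intermediate
26 | 4-hydroxybenzoic acid | OC(=O)c1ccc(O)cc1 | starting material
27 | tert-butyldimethylsilyl 4-(tert-butyldimethylsilyloxy)benzoate | CC(C)(C)[Si](C)(C)OC(=O)c1ccc(O[Si](C)(C)C(C)(C)C)cc1 | intermediate (not isolated)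
28 | 4-(tert-butyldimethylsilyloxy)benzoic acid | CC(C)(C)[Si](C)(C)Oc1ccc(cc1)C(=O)O | intermediate
29 | C1 angelate C5 4-(tert-butyldimethylsilyloxy)benzoate (C10 OH free) | C/C=C(/C)C(=O)O[C@@H]1C=C(C)C[C@H](OC(=O)c2ccc(O[Si](C)(C)C(C)(C)C)cc2)[C@@H]2[C@]1(C)CC[C@@]2(O)C(C)C | intermediate
30 | CNP0273650.2, the C1 angelate C5 4-hydroxybenzoate (1R,5S,6S,7S,10R) | C/C=C(/C)C(=O)O[C@@H]1C=C(C)C[C@H](OC(=O)c2ccc(O)cc2)[C@@H]2[C@]1(C)CC[C@@]2(O)C(C)C | target

Total step count: 19. Longest linear sequence: 18 steps (steps 1 to 16, 18 and 19, from 2-methylcyclohexane-1,3-dione).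

Steps most likely to fail

Step 13 (ring expansion). The zinc carbenoid may add too slowly to the hindered, tetrasubstituted enol ether, so that the enol ether hydrolyses back to the ketone. In the iron stage an external cyclopropane bond may break or silyl groups may be lost, and the loss of HCl may be incomplete. In the fallback the carbon would be inserted by a dihalocarbene, through a different ring-opening mechanism. Enol ether 17 would be treated with CHBr3 and KOt-Bu in pentane at –20 °C to give the 2,2-dibromo siloxycyclopropane F1. On warming in toluene this should open in an electrocyclic cyclopropyl-to-allyl fashion, with loss of bromotrimethylsilane, to the 2-bromo enone F2. Reduction of the vinylic C–Br bond with Bu3SnH and Pd(PPh3)4 (zerovalent palladium) brings the route back at enone 20.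

Step 14 (C1 reduction). Facial selectivity may be insufficient, because the inherent bias of the ketone (hydride delivery anti to the C7 methyl) opposes the catalyst. The fallback uses that bias instead of fighting it. Luche reduction of enone 20 (NaBH4, CeCl3·7H2O, MeOH, –78 °C) should give the C1 epimer, the β allylic alcohol F3. A Mitsunobu esterification with angelic acid 22 (PPh3, diisopropyl azodicarboxylate, toluene) would then invert C1 and lead directly to angelate 24, so that step 15 is skipped. The displacement at this neopentyl-type allylic carbon is hindered and is the weak point of this fallback.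

Step 7 (hydroboration). Borane may not discriminate the two faces well enough, since the α isopropyl group opposes the two β groups, or hydride may be delivered from the C10 borate on the β face; either would give the cis-fused isomer.

Further compounds
F1 | step 13 | 2,2-dibromo siloxycyclopropane (CBr2 bridging C1 and C3; C5 OTBS; C10 OTMS) | C[Si](C)(C)OC13C(Br)(Br)C1(C)C[C@H](O[Si](C)(C)C(C)(C)C)[C@@H]2[C@]3(C)CC[C@@]2(O[Si](C)(C)C)C(C)C
F2 | step 13 | 2-bromo C1 enone with C2=C3 (C5 OTBS; C10 OTMS) | O=C1C(Br)=C(C)C[C@H](O[Si](C)(C)C(C)(C)C)[C@@H]2[C@]1(C)CC[C@@]2(O[Si](C)(C)C)C(C)C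
F3 | step 14 | C1 epimer of 21 (C1 OH β; C5 OTBS; C10 OTMS) | O[C@H]1C=C(C)C[C@H](O[Si](C)(C)C(C)(C)C)[C@@H]2[C@]1(C)CC[C@@]2(O[Si](C)(C)C)C(C)C
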